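The numbers in the tables stem from a simulated flask on assumed constants; the scatter is artificial.

Birch holds 3.00 times the Q of alder, and at 7.0 min it shows about the L that alder shows at 21 min: 0.410 M against 0.434 M, each with a scatter of 0.01 M.

| flask | G | Q | time |
|---|---|---|---|
| alder | 1.00 M | 0.100 M |  |
| birch | 1.00 M | 0.300 M |  |
| larch | 0.500 M | 0.100 M |  |
| oak | 1.00 M | 0.100 M | 70 min |

- alder run (time / min: [L] / M): 7.0: 0.155; 14: 0.308; 21: 0.434; 28: 0.527; 35: 0.637
- birch run (time / min: [L] / M): 7.0: 0.410; 14: 0.719; 21: 0.878; 28: 0.965; 35: 1.003
- larch run (time / min: [L] / M): 7.0: 0.093; 14: 0.177; 21: 0.259; 28: 0.332; 35: 0.366

(readings scatter by 0.01 M)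

- order of the initial rate in [Q], near the charge of the alder run, the rate being that where two percent of its G are L
- order of the initial rate in [G], near the charge of the alder run, the rate being that where two percent of its G are L (one fixed amount of L, the same in the runs compared)
- L in the oak run at 70 min, as a share of the G charged
- which of these the readings show (the catalyst wakes slowly / two substrates go astray together / the substrate pairs with itself)

- Overall: G -> L, with Q as catalyst.
- Constant volume, constant temperature.
- What is held in complexes is read along with the free species.
- An order is taken over about fifteen percent of the charge, up and down.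

The oak run has the charge of alder, and at 70 min it stands at 7.00 M·min: that is our catalyst clock, the Q concentration multiplied by the minutes. We read each flask on this clock instead of on minutes.

Two extreme flasks can be solved in the head. In each, the share of G left falls exponentially with the clock at a steady pace, which is the pseudo-first-order constant divided by Q. The slow flask keeps the opening pace of alder over its first 14 min, and the fast one keeps the pace of birch between 14 min and 28 min:

slow pace 0.263 M⁻¹ min⁻¹, so oak turns 84.1%

fast pace 0.496 M⁻¹ min⁻¹, so oak turns 96.9%

We expect the real oak run between these, since its G starts at the charge that gave the slow pace and thins toward the stretch that gave the fast one, and the slow pace is lower than the fast one. The upper end is loose, because it rests on 0.0350 M of G left in birch, with a scatter of 0.01 M.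

Birch has the same G charge, so we read the oak clock on it directly, replacing the curve by its chord between two readings:

birch time 23.3 min, between 21 min and 28 min

our share 90.7%

The forecast gives 90%, with a range of 86% to 94%, on the same route as ours: “The oak run at 70 min equals birch at about 23 min”. It puts the order in Q at 1 (0.9 to 1.08) and the order in G at 0.65 (0.52 to 0.8), and it chooses: the substrate pairs with itself.

The oak run gives 91.2%, the order in Q comes to 1.0 and the order in G to 0.65, and what the readings show is this: the substrate pairs with itself.

    Q + G → L + Q (0.5646 M⁻¹ min⁻¹)
    2 G ⇌ G2, settled at all times (1.480 M⁻¹)

The clock holds at the quarter marks, where alder at 11.1 min stands at 1.11 M·min and birch at 3.70 min stands at 1.11 M·min. Birch needs 2.50 M·min on the clock to turn half of its 1.00 M of G, while larch needs 2.02 M·min to turn half of its 0.500 M, a shorter span. The oak clock of 7.00 M·min spans 2.80 of the birch span and 3.47 of the larch span.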